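(The numbers in the tables are simulated with constants of no real substance; scatter was added.)

Take the earlier runs first, and read the dusk run from its tail.

| flask | substrate | partner | temperature | remark | time |
|---|---|---|---|---|---|
| midnight | 0.10 M | 1.2 equiv | 45 °C | run made earlier |  |
| dusk | 0.10 M | 5 equiv | 58 °C | run made earlier |  |
| summer | 0.050 M | 2.5 equiv | 45 °C | run made earlier |  |
| north-east | 0.10 M | 2.50 equiv | 50 °C |  | 20 min |
| west | 0.10 M | 2.50 equiv | 58 °C |  | 20 min |
| south-west | 0.10 M | 2.50 equiv | 66 °C |  | 20 min |

| run | time / min | target / % | over-reaction product / % | open intermediate / % | substrate / % |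
|---|---|---|---|---|---|
| midnight | 1.00 | 2 | 2 | 22 | 78 |
| midnight | 3.00 | 1 | 0 | 56 | 48 |
| midnight | 6.00 | 6 | 0 | 71 | 21 |
| midnight | 8.00 | 10 | 0 | 75 | 14 |
| midnight | 12.0 | 14 | 1 | 76 | 8 |
| midnight | 15.0 | 22 | 1 | 71 | 6 |
| dusk | 1.00 | 4 | 1 | 64 | 31 |
| dusk | 3.00 | 39 | 6 | 55 | 3 |
| dusk | 6.00 | 66 | 18 | 16 | 1 |
| dusk | 8.00 | 69 | 32 | 4 | 1 |
| dusk | 12.0 | 51 | 47 | 0 | 0 |
| dusk | 15.0 | 41 | 60 | 0 | 0 |
| summer | 3.00 | 1 | 0 | 54 | 45 |
| summer | 6.00 | 4 | 1 | 69 | 23 |
| summer | 10.0 | 16 | 2 | 77 | 10 |
| summer | 12.0 | 21 | 0 | 72 | 6 |
| summer | 15.0 | 28 | 3 | 65 | 2 |

(standard deviation of a reading: 1.5 percentage points)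

* which of these there is most of at the end, counted by the substrate in it, north-east (over-reaction product / target / open intermediate / substrate)
* which of these there is most of at the end, counted by the substrate in it, west (over-reaction product / target / open intermediate / substrate)
* which of these there is most of at the end, counted by the substrate in it, south-west (over-reaction product / target / open intermediate / substrate)
* the largest of these amounts at the end, in percent of the substrate charged, north-east
* the largest of these amounts at the end, in percent of the substrate charged, west
* the largest of these amounts at the end, in percent of the substrate charged, south-west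

Two times matter here: how long open intermediate takes to become target, and how long target survives.

In dusk, target falls at 0.0756 min⁻¹ between 8.00 min and 12.0 min, then at 0.0728 min⁻¹ up to 15.0 min. That is nearly the same rate at a lower level, so [target] sets the order: first order. Over the whole stretch the rate reads 0.0744 min⁻¹. Call the survival time of target its half-life at 58 °C, 9.32 min.

Now the making. Dusk's open intermediate drops from 55% to 16% between 3.00 min and 6.00 min, a half-life of 1.68 min. Judge this step by [partner], not by equivalents: midnight (1.2 equiv) and summer (2.5 equiv) hold nearly equal [partner], 0.120 M and 0.125 M, and read 22% and 28% target at 15.0 min.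

West has half of dusk's [partner] at the same temperature. Scale the making time in proportion, which is my own reckoning, to 3.37 min. Making is faster than loss, but not by much. Ignoring the early lag, two such steps in series peak near 7.74 min, well before 20 min. My reckoning leaves 32.8% target in west, so over-reaction product should lead there.

The forecast differs on west. It gives target at 57% for north-east, target at 62% for west and over-reaction product at 57% for south-west, with the caution “The lag and the unknown activation energy for over-reaction add uncertainty.”

The flasks give target at 60.9% in north-east, over-reaction product at 66.5% in west and over-reaction product at 96.2% in south-west.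

    target → over-reaction product (k = 0.0330 min⁻¹, Ea = 103 kJ mol⁻¹)
    open intermediate + second intermediate → target (k = 2.40 M⁻¹ min⁻¹, Ea = 54.0 kJ mol⁻¹)
    substrate ⇌ open intermediate (K = 28.0, k = 0.480 min⁻¹, Ea = 99.0 kJ mol⁻¹, ΔH = 29.0 kJ mol⁻¹)
    partner → second intermediate (k = 0.0450 min⁻¹, Ea = 90.0 kJ mol⁻¹)
    (constants at 50 °C)

South-west holds 96.2% over-reaction product at 20 min against 23.3% in north-east, and the difference in temperature is the main reason. West holds 55.9% target at 10.0 min and 33.1% at 20 min, a net halving time of 13.2 min, longer than the 9.32 min read from dusk, with 15.6% of open intermediate still standing at 10.0 min. Carry it on from dusk's last reading to 20 min: target falls to 28.3%, which leaves 71.7% as over-reaction product, and the dusk run taken to that time holds 73.4%.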